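The strategy rests on the O1–C2H2–C3(=CH2)–C4H=C5H–C5a chain of the seven-membered oxepine ring. This is a branched five-carbon (isoprenoid) bridge from the phenolic oxygen to the adjacent aromatic carbon, and it holds the same atoms as the pyran ring of a 2,2-disubstituted 2H-chromene, but with oxygen on a CH2 branch carbon and not on the branching carbon.
Key disconnection: O1–C2 of the oxepine leads back to a Z-dienylphenol carrying an allylic mesylate, which is the ring-opened, H-shifted isomer (o-quinone methide, 1,7-H shift) of a 2-methyl-2-(mesyloxymethyl)-2H-chromene.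
The chromene is traced to an aryl tertiary propargyl ether (Claisen cascade), and that to 4-hydroxybenzaldehyde and the methyl carbonate of the ethynyl adduct of silyloxyacetone. The stearate is attached at the benzylic alcohol after reduction of the aldehyde.
Order of rings: the benzene ring is bought, the pyran ring is closed in step 4, and the pyran ring is opened and re-closed as the oxepine ring in step 9.
Key step: step 9

Assumption: the target has no stereocentre and is achiral, so there is no enantiomer to select. Its only stereochemical element is the ring-enforced cis C4=C5 alkene, and all chromene intermediates are carried as racemates.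

Step 1
Reactants: 1 1-[(tert-butyldimethylsilyl)oxy]propan-2-one; 2 ethynylmagnesium bromide
Product: 3 rac-1-[(tert-butyldimethylsilyl)oxy]-2-methylbut-3-yn-2-ol
Conditions: THF, 0 °C to rt; aq. NH4Cl
Reagents that add atoms: none
Why: 1,2-addition of an alkynyl Grignard reagent to a methyl ketone, in which the quaternary carbinol centre forms as a racemate, which is harmless because step 9 erases this centre.

Step 2
Reactants: 3 rac-1-[(tert-butyldimethylsilyl)oxy]-2-methylbut-3-yn-2-ol
Product: 4 rac-1-[(tert-butyldimethylsilyl)oxy]-2-methylbut-3-yn-2-yl methyl carbonate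
Conditions: n-BuLi (1.0 equiv), THF, −78 °C; ClCO2Me, −78 to 0 °C
Reagents that add atoms: methyl chloroformate, COC(=O)Cl
Why: O-acylation of a lithium alkoxide with a chloroformate, where one equivalent of base removes only the O–H (far more acidic than the alkyne C–H) and the low temperature suppresses O-to-O silyl migration.

Step 3
Reactants: 4 rac-1-[(tert-butyldimethylsilyl)oxy]-2-methylbut-3-yn-2-yl methyl carbonate; 5 4-hydroxybenzaldehyde
Product: 6 rac-4-({1-[(tert-butyldimethylsilyl)oxy]-2-methylbut-3-yn-2-yl}oxy)benzaldehyde
Conditions: CuCl2·2H2O (1 mol %), DBU, MeCN, 0 °C to rt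
Reagents that add atoms: none
Why: copper-catalysed propargylic substitution, in which the copper acetylide expels methyl carbonate to give a copper allenylidene that the acidic, electron-poor phenol captures at the tertiary carbon, a substrate pairing (terminal tertiary propargylic ester, acceptor-substituted phenol) for which this etherification is well established.

Step 4
Reactants: 6 rac-4-({1-[(tert-butyldimethylsilyl)oxy]-2-methylbut-3-yn-2-yl}oxy)benzaldehyde
Product: 9 rac-2-{[(tert-butyldimethylsilyl)oxy]methyl}-2-methyl-2H-chromene-6-carbaldehyde, via o-allenylphenol 7 (not isolated), via o-quinone methide 8 (not isolated)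
Conditions: 1,2-dichlorobenzene, 180 °C, Ar
Reagents that add atoms: none
Why: aryl propargyl ether Claisen cascade, in which the [3,3] shift to one of the two equivalent ortho positions and enolisation give 7, a 1,5-H shift gives 8 and an oxa-6π electrocyclisation closes the pyran ring, the quaternary C2 staying racemic and the silyl ether and aldehyde being thermally inert.

Step 5
Reactants: 9 rac-2-{[(tert-butyldimethylsilyl)oxy]methyl}-2-methyl-2H-chromene-6-carbaldehyde
Product: 10 rac-(2-{[(tert-butyldimethylsilyl)oxy]methyl}-2-methyl-2H-chromen-6-yl)methanol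
Conditions: NaBH4, MeOH–THF, 0 °C
Reagents that add atoms: none
Why: borohydride reduction of an aromatic aldehyde, which leaves the styrene-type alkene and the silyl ether untouched.

Step 6
Reactants: 10 rac-(2-{[(tert-butyldimethylsilyl)oxy]methyl}-2-methyl-2H-chromen-6-yl)methanol; 11 stearoyl chloride (octadecanoyl chloride)
Product: 12 rac-(2-{[(tert-butyldimethylsilyl)oxy]methyl}-2-methyl-2H-chromen-6-yl)methyl octadecanoate
Conditions: Et3N, DMAP (cat.), CH2Cl2, 0 °C to rt
Reagents that add atoms: none
Why: DMAP-catalysed acylation of the only free hydroxyl group, a primary benzylic alcohol, with an acid chloride.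

Step 7
Reactants: 12 rac-(2-{[(tert-butyldimethylsilyl)oxy]methyl}-2-methyl-2H-chromen-6-yl)methyl octadecanoate
Product: 13 rac-[2-(hydroxymethyl)-2-methyl-2H-chromen-6-yl]methyl octadecanoate
Conditions: TBAF/AcOH (1:1), THF, rt
Reagents that add atoms: none
Why: fluoride-induced desilylation, buffered with acetic acid so that no basic alkoxide or fluoride attacks the ester and no strong acid ionises this p-alkoxybenzyl-type ester.

Step 8
Reactants: 13 rac-[2-(hydroxymethyl)-2-methyl-2H-chromen-6-yl]methyl octadecanoate
Product: 14 rac-(2-methyl-2-{[(methylsulfonyl)oxy]methyl}-2H-chromen-6-yl)methyl octadecanoate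
Conditions: MsCl, Et3N, CH2Cl2, 0 °C
Reagents that add atoms: methanesulfonyl chloride, CS(=O)(=O)Cl
Why: sulfonylation of a primary alcohol, giving a mesylate on a neopentyl-type carbon without β-hydrogen that should resist both substitution and elimination during isolation.

Step 9
Reactants: 14 rac-(2-methyl-2-{[(methylsulfonyl)oxy]methyl}-2H-chromen-6-yl)methyl octadecanoate
Product: 17 (3-methylidene-2,3-dihydro-1-benzoxepin-7-yl)methyl octadecanoate (target), via o-quinone methide 15 (not isolated), via Z-dienylphenol mesylate 16 (not isolated)
Conditions: hν (310 nm, Pyrex), powdered K2CO3, MeCN–THF 1:1 (2 mM, degassed), 25 °C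
Reagents that add atoms: none
Why: Proposed new method: excitation of the styrenyl ether chromophore cleaves O1–C2 by retro-oxa-6π electrocyclisation to the cis o-quinone methide 15, an antarafacial [1,7]-H shift from the inward methyl group to the carbonyl oxygen rearomatises it to the Z-dienylphenol 16, and in 16 the CH2OMs carbon, inert in 14 as a β-aryloxy neopentyl-type centre, has become a 2-substituted allylic electrophile lying against the phenol, so that carbonate-assisted O-alkylation follows in the same flask. The closest known reaction type is the photochemical ring expansion of 2,2-dimethyl-2H-chromenes to 2,5-dihydro-1-benzoxepines, which passes through the same quinone methide and 1,7-H shift, together with the photochromic opening of 2H-chromenes; interception of the dienylphenol by a built-in leaving group has not been shown. The oxepine ring closes by 7-exo-tet SN2 at the CH2OMs carbon (7-endo SN2′ at the =CH2 terminus is degenerate and gives the same compound) and so forms O1–C2 of the product, while no stereocentre is created, the racemic quaternary carbon is erased and the cis C4=C5 alkene is handed down from the cis C3=C4 alkene of the chromene. Because the two pericyclic events are uphill and reversible, turnover depends on the final substitution, which cannot revert and should therefore pull all material through. The first selectivity needed is hydrogen migration from CH3 and not from CH2OMs: the smaller methyl group should take the inward position on ring opening, the only place from which oxygen can be reached, both quinone methide geometries re-equilibrate through 14, and a phenol born from the wrong shift has no allylic leaving group and can only return. The second is O-alkylation ahead of 1,6-elimination of stearate from the p-(acyloxymethyl)phenoxide, secured by the Z-alkene that holds the allylic mesylate within bonding distance of oxygen, by ambient temperature, and by a sparingly soluble weak base and high dilution that keep free phenoxide and bimolecular alkylation to a minimum.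

Compound list
1 | 1-[(tert-butyldimethylsilyl)oxy]propan-2-one | CC(=O)CO[Si](C)(C)C(C)(C)C | starting material
2 | ethynylmagnesium bromide | C#C[Mg]Br | starting material
3 | rac-1-[(tert-butyldimethylsilyl)oxy]-2-methylbut-3-yn-2-ol | C#CC(C)(O)CO[Si](C)(C)C(C)(C)C | intermediate
4 | rac-1-[(tert-butyldimethylsilyl)oxy]-2-methylbut-3-yn-2-yl methyl carbonate | C#CC(C)(CO[Si](C)(C)C(C)(C)C)OC(=O)OC | intermediate
5 | 4-hydroxybenzaldehyde | O=Cc1ccc(O)cc1 | starting material
6 | rac-4-({1-[(tert-butyldimethylsilyl)oxy]-2-methylbut-3-yn-2-yl}oxy)benzaldehyde | C#CC(C)(CO[Si](C)(C)C(C)(C)C)Oc1ccc(C=O)cc1 | intermediate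
7 | 3-{4-[(tert-butyldimethylsilyl)oxy]-3-methylbuta-1,2-dien-1-yl}-4-hydroxybenzaldehyde (o-allenylphenol, racemic allene axis, not isolated) | O=Cc1ccc(O)c(C=C=C(C)CO[Si](C)(C)C(C)(C)C)c1 | intermediate
8 | 3-{(Z)-4-[(tert-butyldimethylsilyl)oxy]-3-methylbut-2-en-1-ylidene}-4-oxocyclohexa-1,5-diene-1-carbaldehyde (o-quinone methide, side chain cis to C=O, terminal alkene geometry open, not isolated) | O=C1C=CC(C=O)=C/C1=C/C=C(C)CO[Si](C)(C)C(C)(C)C | intermediate
9 | rac-2-{[(tert-butyldimethylsilyl)oxy]methyl}-2-methyl-2H-chromene-6-carbaldehyde | O=Cc1ccc2OC(C)(CO[Si](C)(C)C(C)(C)C)C=Cc2c1 | intermediate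
10 | rac-(2-{[(tert-butyldimethylsilyl)oxy]methyl}-2-methyl-2H-chromen-6-yl)methanol | OCc1ccc2OC(C)(CO[Si](C)(C)C(C)(C)C)C=Cc2c1 | intermediate
11 | stearoyl chloride (octadecanoyl chloride) | CCCCCCCCCCCCCCCCCC(=O)Cl | starting material
12 | rac-(2-{[(tert-butyldimethylsilyl)oxy]methyl}-2-methyl-2H-chromen-6-yl)methyl octadecanoate | CCCCCCCCCCCCCCCCCC(=O)OCc1ccc2OC(C)(CO[Si](C)(C)C(C)(C)C)C=Cc2c1 | intermediate
13 | rac-[2-(hydroxymethyl)-2-methyl-2H-chromen-6-yl]methyl octadecanoate | CCCCCCCCCCCCCCCCCC(=O)OCc1ccc2OC(C)(CO)C=Cc2c1 | intermediate
14 | rac-(2-methyl-2-{[(methylsulfonyl)oxy]methyl}-2H-chromen-6-yl)methyl octadecanoate | CCCCCCCCCCCCCCCCCC(=O)OCc1ccc2OC(C)(COS(C)(=O)=O)C=Cc2c1 | intermediate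
15 | {3-[(Z)-(2E)-3-methyl-4-[(methylsulfonyl)oxy]but-2-en-1-ylidene]-4-oxocyclohexa-1,5-dien-1-yl}methyl octadecanoate (o-quinone methide, side chain cis to C=O, methyl group inward, not isolated) | O=C1C=CC(COC(=O)CCCCCCCCCCCCCCCCC)=C/C1=C/C=C(\C)COS(C)(=O)=O | intermediate
16 | 4-hydroxy-3-[(1Z)-3-{[(methylsulfonyl)oxy]methyl}buta-1,3-dien-1-yl]benzyl octadecanoate (not isolated) | CCCCCCCCCCCCCCCCCC(=O)OCc1ccc(O)c(/C=C\C(=C)COS(C)(=O)=O)c1 | intermediate
17 | (3-methylidene-2,3-dihydro-1-benzoxepin-7-yl)methyl octadecanoate, CNP0302126.0 (achiral, ring alkene cis) | C=C1C=Cc2cc(COC(=O)CCCCCCCCCCCCCCCCC)ccc2OC1 | target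

Total step count: 9
Longest linear sequence: 9 steps (1 to 17; compounds 5 and 11 enter in steps 3 and 6)

Steps most likely to fail

1. Step 9.
Several processes could defeat it:
- Re-closure of the pyran may outrun the H shift after every photon.
- Hydrogen may migrate from the oxygen-bearing carbon.
- The open form may isomerise from Z to E.
- The transient phenoxide may lose stearate by 1,6-elimination.
- Continued irradiation may degrade the product.

The fallback uses only known chemistry and needs neither a chromene nor a free p-(acyloxymethyl)phenoxide. It sets out from 5 and comes back at 17.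
- Duff ortho-formylation of 5 (hexamethylenetetramine, TFA, reflux, then aq. HCl) should give 4-hydroxyisophthalaldehyde F1.
- Williamson etherification with excess 3-chloro-2-(chloromethyl)prop-1-ene (K2CO3, DMF) should give 4-{[2-(chloromethyl)prop-2-en-1-yl]oxy}isophthalaldehyde F2.
- Heating with PPh3 in MeCN should give the allylic phosphonium chloride F3.
- An intramolecular Wittig olefination under high dilution (K2CO3, 18-crown-6 cat., THF, reflux) follows. Only the ortho formyl group is within reach of the ylide and the ring enforces the cis alkene, so this should close the oxepine to 3-methylidene-2,3-dihydro-1-benzoxepine-7-carbaldehyde F4.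
- NaBH4 reduction should give (3-methylidene-2,3-dihydro-1-benzoxepin-7-yl)methanol F5.
- Acylation with 11 (Et3N, DMAP, CH2Cl2) gives 17.

2. Step 3.
The β-silyloxy group withdraws electron density and crowds the tertiary centre. Ionisation of the carbonate may then become slow, and elimination toward the enyne or oxidative alkyne coupling may outrun etherification.

The fallback builds the pyran ring by an aldol/oxa-Michael annulation and not through a propargyl ether. It sets out from 1 and comes back at 9.
- Kabbe condensation of 1 with 5′-bromo-2′-hydroxyacetophenone (pyrrolidine, MeOH, 60 °C) should give rac-6-bromo-2-{[(tert-butyldimethylsilyl)oxy]methyl}-2-methylchroman-4-one F6.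
- NaBH4 should give the chroman-4-ol F7 as a mixture of diastereomers.
- Acid-free dehydration (MsCl, Et3N, CH2Cl2, 0 °C to rt) should give rac-6-bromo-2-{[(tert-butyldimethylsilyl)oxy]methyl}-2-methyl-2H-chromene F8.
- Bromine–lithium exchange (n-BuLi, THF, −78 °C) followed by DMF gives 9.

3. Step 7.
Fluoride attack at the hindered neopentyl-type silyl ether may be sluggish under buffering. The forcing conditions then needed could cleave or transfer the acyl group of the sensitive benzylic ester.

The fallback reorders the events so that fluoride never meets the ester. It sets out from 9 and comes back at 14.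
- Desilylation of 9 (TBAF, THF, 0 °C) should give rac-2-(hydroxymethyl)-2-methyl-2H-chromene-6-carbaldehyde F9.
- Mesylation (MsCl, Et3N, CH2Cl2) should give rac-(6-formyl-2-methyl-2H-chromen-2-yl)methyl methanesulfonate F10.
- NaBH4 (MeOH–THF, 0 °C) should reduce only the aldehyde, the neopentyl-type mesylate being inert to borohydride, to give rac-[6-(hydroxymethyl)-2-methyl-2H-chromen-2-yl]methyl methanesulfonate F11.
- Acylation with 11 (Et3N, DMAP, CH2Cl2) gives 14.

Further compounds
F1 | step 9 | 4-hydroxyisophthalaldehyde | O=Cc1ccc(O)c(C=O)c1
F2 | step 9 | 4-{[2-(chloromethyl)prop-2-en-1-yl]oxy}isophthalaldehyde | O=Cc1ccc(OCC(=C)CCl)c(C=O)c1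
F3 | step 9 | {2-[(2,4-diformylphenoxy)methyl]prop-2-en-1-yl}triphenylphosphonium chloride | O=Cc1ccc(OCC(=C)C[P+](c2ccccc2)(c2ccccc2)c2ccccc2)c(C=O)c1.[Cl-]
F4 | step 9 | 3-methylidene-2,3-dihydro-1-benzoxepine-7-carbaldehyde | C=C1C=Cc2cc(C=O)ccc2OC1
F5 | step 9 | (3-methylidene-2,3-dihydro-1-benzoxepin-7-yl)methanol | C=C1C=Cc2cc(CO)ccc2OC1
F6 | step 3 | rac-6-bromo-2-{[(tert-butyldimethylsilyl)oxy]methyl}-2-methylchroman-4-one | O=C1CC(C)(CO[Si](C)(C)C(C)(C)C)Oc2ccc(Br)cc12
F7 | step 3 | 6-bromo-2-{[(tert-butyldimethylsilyl)oxy]methyl}-2-methylchroman-4-ol (racemic, mixture of diastereomers) | OC1CC(C)(CO[Si](C)(C)C(C)(C)C)Oc2ccc(Br)cc12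
F8 | step 3 | rac-6-bromo-2-{[(tert-butyldimethylsilyl)oxy]methyl}-2-methyl-2H-chromene | CC1(CO[Si](C)(C)C(C)(C)C)C=Cc2cc(Br)ccc2O1
F9 | step 7 | rac-2-(hydroxymethyl)-2-methyl-2H-chromene-6-carbaldehyde | O=Cc1ccc2OC(C)(CO)C=Cc2c1
F10 | step 7 | rac-(6-formyl-2-methyl-2H-chromen-2-yl)methyl methanesulfonate | O=Cc1ccc2OC(C)(COS(C)(=O)=O)C=Cc2c1
F11 | step 7 | rac-[6-(hydroxymethyl)-2-methyl-2H-chromen-2-yl]methyl methanesulfonate | OCc1ccc2OC(C)(COS(C)(=O)=O)C=Cc2c1
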